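## Retrosynthetic overview

1. C2–C3: the acetate arm is added last, by a silyl ketene acetal attacking the C3 peroxycarbenium ion of a 3-methoxy-1,2-dioxane (sets C3).
2. O1–C6: the 1,2-dioxane, the only ring, is closed before that by 6-exo iodoperoxidation of a C3 hydroperoxy acetal onto an E C6=C7 alkene (sets C6); C7–I is then reduced to C7–H.
3. C7–C8 and C6–ethyl in one operation: syn-ethylcupration of a terminal alkyne (C6≡C7) and alkylation of the C7 alkenylcopper with the side-chain iodide.
4. Enabling feature: ring carbon C6 is fully substituted and carries an ethyl group next to the exocyclic C7 methylene, so Et–C6=C7–C8 is the imprint of a cis ethyl–copper addition to a 1-alkyne, and C6 lies four atoms from the C3 peroxy oxygen (6-exo).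
5. Stereocentres: C4 is bought (Evans alkylation) and relayed to C6 and C3 inside the ring; C10 comes from a catalytic enal ethylation relayed by a Johnson–Claisen rearrangement.

Key step: step 10

Locants in the text: C1 is the ester carbonyl, C3–C6 are the ring carbons, C7–C14 the side chain; the target is 3S,4S,6S,10R with an E C11=C12 alkene.
Remark: ring carbon C3 is an epimeric acetal centre in 22–24; both epimers converge on cation 26, so C3 is left undefined in their SMILES.

## Route

Step 1
Reactants: 1 (E)-pent-2-enal; 2 diethylzinc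
Product: 3 (3R,4E)-hept-4-en-3-ol
Conditions: Et2Zn, (+)-DAIB (cat.), toluene, 0 °C; aq. NH4Cl
Reagents that add atoms: none
Why: Noyori-type amino-alcohol-catalysed enantioselective 1,2-addition of diethylzinc to an enal; the (2R)-configured catalyst, the enantiomer of the one that gives S alcohols, should give the R carbinol.

Step 2
Reactants: 3 (3R,4E)-hept-4-en-3-ol; 4 triethyl orthoacetate
Product: 6 ethyl (3R,4E)-3-ethylhept-4-enoate, via ketene acetal 5 (not isolated)
Conditions: CH3C(OEt)3 (excess), EtCO2H (cat.), 140 °C, EtOH distilled off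
Reagents that add atoms: none
Why: Johnson–Claisen rearrangement through a chair transition state with the carbinol ethyl group equatorial, which transfers the R carbinol configuration suprafacially to the new R stereocentre (C10 of the target) and gives the E alkene.

Step 3
Reactants: 6 ethyl (3R,4E)-3-ethylhept-4-enoate
Product: 7 (3R,4E)-3-ethylhept-4-en-1-ol
Conditions: LiAlH4, Et2O, 0 °C
Reagents that add atoms: none
Why: Hydride reduction of an ester to the primary alcohol; the isolated alkene and the β-stereocentre are not touched.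

Step 4
Reactants: 7 (3R,4E)-3-ethylhept-4-en-1-ol
Product: 8 (3E,5R)-5-ethyl-7-iodohept-3-ene
Conditions: I2, PPh3, imidazole, CH2Cl2, 0 °C to rt
Reagents that add atoms: iodine, II
Why: Appel-type (Garegg–Samuelsson) iodination of a primary alcohol by SN2 at the CH2 carbon, remote from the stereocentre and the alkene.

Step 5
Reactants: 9 (R)-4-benzyl-1,3-oxazolidin-2-one; 10 butanoyl chloride
Product: 11 (R)-4-benzyl-3-butanoyl-1,3-oxazolidin-2-one
Conditions: n-BuLi, THF, −78 °C; then 10
Reagents that add atoms: none
Why: N-acylation of the lithiated Evans auxiliary with an acid chloride.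

Step 6
Reactants: 11 (R)-4-benzyl-3-butanoyl-1,3-oxazolidin-2-one; 12 3-bromoprop-1-yne
Product: 14 (R)-4-benzyl-3-[(2S)-2-ethylpent-4-ynoyl]-1,3-oxazolidin-2-one, via sodium Z-enolate 13 (not isolated)
Conditions: NaHMDS, THF, −78 °C; then 12, −78 to −45 °C
Reagents that add atoms: none
Why: Evans asymmetric alkylation; the chelated Z-enolate is propargylated on the face opposite the benzyl group, which sets the S centre that becomes C4.

Step 7
Reactants: 14 (R)-4-benzyl-3-[(2S)-2-ethylpent-4-ynoyl]-1,3-oxazolidin-2-one
Product: 15 (2S)-2-ethylpent-4-yn-1-ol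
Conditions: LiBH4, MeOH (1 equiv), Et2O, 0 °C
Reagents that add atoms: none
Why: Reductive cleavage of the N-acyl oxazolidinone at the exocyclic carbonyl, which releases the auxiliary without epimerising the α-centre.

Step 8
Reactants: 15 (2S)-2-ethylpent-4-yn-1-ol
Product: 16 (2S)-2-ethylpent-4-ynal
Conditions: TEMPO (cat.), PhI(OAc)2, CH2Cl2, rt
Reagents that add atoms: none
Why: Oxoammonium (TEMPO/BAIB) oxidation of a primary alcohol under non-basic conditions, so the α-stereocentre and the alkyne should survive.

Step 9
Reactants: 16 (2S)-2-ethylpent-4-ynal; 17 trimethyl orthoformate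
Product: 18 (4S)-4-(dimethoxymethyl)hex-1-yne
Conditions: HC(OMe)3, PPTS (cat.), MeOH, rt
Reagents that add atoms: none
Why: Acid-catalysed acetalisation; the acetal protects C3 through the organocopper step and is the precursor of the hydroperoxy acetal.

Step 10
Reactants: 18 (4S)-4-(dimethoxymethyl)hex-1-yne; 19 ethylmagnesium bromide; 8 (3E,5R)-5-ethyl-7-iodohept-3-ene
Product: 21 (2S,4E,8R,9E)-2,4,8-triethyl-1,1-dimethoxydodeca-4,9-diene, via alkenylcopper 20 (not isolated)
Conditions: EtMgBr, CuBr·SMe2, Et2O/Me2S, −45 °C; 18, −25 °C; then 8, HMPA, P(OEt)3, THF, −25 °C to rt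
Reagents that add atoms: none
Why: Ethylcopper (from EtMgBr and CuBr) adds syn across the terminal alkyne, ethyl to the internal carbon C6 and copper to the terminal carbon C7, and the configurationally stable alkenylcopper is then alkylated with retention by the primary iodide, which forms the C7–C8 bond. The closest known reaction type is the Normant carbocupration of 1-alkynes followed by alkylation of the alkenylcopper in the presence of HMPA and a phosphite. No ring is closed and no stereocentre is created, but two C–C bonds are made in one flask, the whole C3–C14 skeleton is assembled from three simple pieces, and the E geometry (ethyl and C8 cis) that later steers the configuration of C6 is fixed by the syn addition. The step needs regioselectivity (copper on the terminal carbon), retention of alkene geometry and chemoselectivity; the unhindered terminal alkyne, the low temperature, and the absence of acidic or electrophilic groups other than the C–I bond (the acetal and the internal E alkene of 8 are inert) secure these.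

Step 11
Reactants: 21 (2S,4E,8R,9E)-2,4,8-triethyl-1,1-dimethoxydodeca-4,9-diene
Product: 22 (2S,4E,8R,9E)-2,4,8-triethyl-1-methoxydodeca-4,9-dien-1-yl hydroperoxide
Conditions: H2O2 (anhydrous, in Et2O, excess), CSA (cat.), 0 °C
Reagents that add atoms: hydrogen peroxide, OO
Why: Acid-catalysed transperacetalisation (Rieche-type exchange of one acetal methoxy group for OOH) via the oxocarbenium ion; at 0 °C the alkenes and the adjacent C4 centre should not be affected.

Step 12
Reactants: 22 (2S,4E,8R,9E)-2,4,8-triethyl-1-methoxydodeca-4,9-dien-1-yl hydroperoxide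
Product: 23 (4S,6R)-4,6-diethyl-6-[(1S,4R,5E)-4-ethyl-1-iodooct-5-en-1-yl]-3-methoxy-1,2-dioxane
Conditions: NIS, CH2Cl2, −20 to 0 °C, dark
Reagents that add atoms: N-iodosuccinimide, O=C1CCC(=O)N1I
Why: Dussault-type 6-exo iodoperoxidation of an unsaturated hydroperoxy acetal: the OOH attacks the tertiary C6 anti to the iodonium ion in a chair in which the C4 ethyl is equatorial and the C5–C4 bond eclipses the C6=C7 bond rather than the C6–ethyl bond (H, not C8, is cis to C5 in the E alkene), so C7 becomes axial and the two ethyl groups cis, which sets C6.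

Step 13
Reactants: 23 (4S,6R)-4,6-diethyl-6-[(1S,4R,5E)-4-ethyl-1-iodooct-5-en-1-yl]-3-methoxy-1,2-dioxane
Product: 24 (4S,6S)-4,6-diethyl-6-[(4R,5E)-4-ethyloct-5-en-1-yl]-3-methoxy-1,2-dioxane
Conditions: Bu3SnH (large excess, ≥2 M), Et3B/air (cat.), toluene, 0 °C
Reagents that add atoms: none
Why: Radical-chain hydrodeiodination; a high stannane concentration should let hydrogen transfer outrun 3-exo attack of the β-peroxy C7 radical on the O–O bond and 5-exo closure onto the C11=C12 alkene, and C6 is not involved.

Step 14
Reactants: 24 (4S,6S)-4,6-diethyl-6-[(4R,5E)-4-ethyloct-5-en-1-yl]-3-methoxy-1,2-dioxane; 25 1-(tert-butyldimethylsilyloxy)-1-methoxyethene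
Product: 27 methyl 2-[(3S,4S,6S)-4,6-diethyl-6-[(4R,5E)-4-ethyloct-5-en-1-yl]-1,2-dioxan-3-yl]acetate, via peroxycarbenium ion 26 (not isolated)
Conditions: 25, TMSOTf (cat.), CH2Cl2, −78 °C
Reagents that add atoms: none
Why: Dussault-type substitution of a cyclic peroxyacetal through its peroxycarbenium ion (Mukaiyama-type addition of a silyl ketene acetal): the half-chair is locked by the two equatorial ethyl groups at C4 and C6, and axial attack anti to the axial C7 chain should give the 3,4-cis acetate arm and so set C3.

## Compound list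

1 | (E)-pent-2-enal | CC/C=C/C=O | starting material
2 | diethylzinc | CC[Zn]CC | starting material
3 | (3R,4E)-hept-4-en-3-ol | CC/C=C/[C@H](O)CC | intermediate
4 | triethyl orthoacetate | CCOC(C)(OCC)OCC | starting material
5 | 1-ethoxy-1-{[(3R,4E)-hept-4-en-3-yl]oxy}ethene (ketene acetal) | C=C(OCC)O[C@H](CC)/C=C/CC | intermediate
6 | ethyl (3R,4E)-3-ethylhept-4-enoate | CC/C=C/[C@H](CC)CC(=O)OCC | intermediate
7 | (3R,4E)-3-ethylhept-4-en-1-ol | CC/C=C/[C@H](CC)CCO | intermediate
8 | (3E,5R)-5-ethyl-7-iodohept-3-ene | CC/C=C/[C@H](CC)CCI | intermediate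
9 | (R)-4-benzyl-1,3-oxazolidin-2-one | O=C1N[C@H](Cc2ccccc2)CO1 | starting material
10 | butanoyl chloride | CCCC(=O)Cl | starting material
11 | (R)-4-benzyl-3-butanoyl-1,3-oxazolidin-2-one | CCCC(=O)N1[C@H](Cc2ccccc2)COC1=O | intermediate
12 | 3-bromoprop-1-yne (propargyl bromide) | C#CCBr | starting material
13 | sodium (Z)-enolate of 11 | CC/C=C(\[O-])N1[C@H](Cc2ccccc2)COC1=O.[Na+] | intermediate
14 | (R)-4-benzyl-3-[(2S)-2-ethylpent-4-ynoyl]-1,3-oxazolidin-2-one | C#CC[C@H](CC)C(=O)N1[C@H](Cc2ccccc2)COC1=O | intermediate
15 | (2S)-2-ethylpent-4-yn-1-ol | C#CC[C@H](CC)CO | intermediate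
16 | (2S)-2-ethylpent-4-ynal | C#CC[C@H](CC)C=O | intermediate
17 | trimethyl orthoformate | COC(OC)OC | starting material
18 | (4S)-4-(dimethoxymethyl)hex-1-yne | C#CC[C@H](CC)C(OC)OC | intermediate
19 | ethylmagnesium bromide | CC[Mg]Br | starting material
20 | [(1E,4S)-4-(dimethoxymethyl)-2-ethylhex-1-en-1-yl]copper | [Cu]/C=C(CC)/C[C@H](CC)C(OC)OC | intermediate
21 | (2S,4E,8R,9E)-2,4,8-triethyl-1,1-dimethoxydodeca-4,9-diene | CC/C=C/[C@H](CC)CC/C=C(CC)/C[C@H](CC)C(OC)OC | intermediate
22 | (2S,4E,8R,9E)-2,4,8-triethyl-1-methoxydodeca-4,9-dien-1-yl hydroperoxide (both C1 epimers) | CC/C=C/[C@H](CC)CC/C=C(CC)/C[C@H](CC)C(OC)OO | intermediate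
23 | (4S,6R)-4,6-diethyl-6-[(1S,4R,5E)-4-ethyl-1-iodooct-5-en-1-yl]-3-methoxy-1,2-dioxane (both C3 epimers) | CC/C=C/[C@H](CC)CC[C@H](I)[C@@]1(CC)C[C@H](CC)C(OC)OO1 | intermediate
24 | (4S,6S)-4,6-diethyl-6-[(4R,5E)-4-ethyloct-5-en-1-yl]-3-methoxy-1,2-dioxane (both C3 epimers) | CC/C=C/[C@H](CC)CCC[C@@]1(CC)C[C@H](CC)C(OC)OO1 | intermediate
25 | 1-(tert-butyldimethylsilyloxy)-1-methoxyethene | C=C(OC)O[Si](C)(C)C(C)(C)C | starting material
26 | (4S,6S)-4,6-diethyl-6-[(4R,5E)-4-ethyloct-5-en-1-yl]-1,2-dioxan-3-ylium (peroxycarbenium) triflate | CC/C=C/[C@H](CC)CCC[C@@]1(CC)C[C@H](CC)C=[O+]O1.[O-]S(=O)(=O)C(F)(F)F | intermediate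
27 | methyl 2-[(3S,4S,6S)-4,6-diethyl-6-[(4R,5E)-4-ethyloct-5-en-1-yl]-1,2-dioxan-3-yl]acetate | CC/C=C/[C@H](CC)CCC[C@@]1(CC)C[C@H](CC)[C@H](CC(=O)OC)OO1 | target

## Step count and risks

Total steps: 14. Longest linear sequence: 10 (steps 5 to 14); the side-chain branch (steps 1 to 4) joins at step 10.

Steps most likely to fail:

Step 12. The ring closure may show poor facial selectivity at C6, or the iodonium source may engage the distal C11=C12 alkene. The fallback sets out from 21 and comes back at 24, so that steps 11 to 13 are not needed. Isayama–Mukaiyama peroxidation of 21 (Co(thd)2 cat., O2, Et3SiH, 1,2-dichloroethane, rt) should place the peroxide at the tertiary C6 by Markovnikov hydrogen-atom transfer to the trisubstituted alkene, in preference to the 1,2-disubstituted one. This would give (2S,8R,9E)-2,4,8-triethyl-1,1-dimethoxydodec-9-en-4-yl triethylsilyl peroxide F3 as both C6 epimers. Acid (TsOH cat., CH2Cl2) should then close the silyl peroxide onto the acetal with loss of the silyl group to give 24 and its C6 epimer, which would be separated by chromatography. This gives up the control of C6 but uses chemistry that is established for 1,2-dioxanes of this family.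

Step 13. The β-peroxy C7 radical may open the O–O bond to an epoxide, or cyclise onto the C11=C12 alkene, before it takes up hydrogen. The fallback sets out from 22 and comes back at 24, replacing steps 12 and 13. Cycloperoxymercuration of 22 (Hg(OAc)2, HClO4 cat., CH2Cl2, 0 °C) should give, through the same chair, (4S,6R)-6-[(1S,4R,5E)-1-(acetoxymercurio)-4-ethyloct-5-en-1-yl]-4,6-diethyl-3-methoxy-1,2-dioxane F4. Hydridodemercuration in the same flask (NaBH4, aq. NaOH, 0 °C) should then give 24. The alkylmercury hydride chain is the classical way to reduce peroxymercurials and transfers hydrogen to the radical very fast.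

Step 10. The alkylation of the alkenylcopper by the unactivated primary iodide may be slow, so that protonation, thermal decay or homocoupling of the copper species take over. The fallback sets out from 18 and 8 and comes back at 21. The ethylcupration of 18 is run as before, but alkenylcopper 20 is quenched with iodine to give (1E,4S)-4-(dimethoxymethyl)-2-ethyl-1-iodohex-1-ene F1. Iodide 8 is converted with zinc dust and LiCl in THF into [(3R,4E)-3-ethylhept-4-en-1-yl]zinc iodide F2. A Negishi coupling of F1 and F2 (Pd(dppf)Cl2 cat., THF/DMA, rt to 50 °C) should then give 21 with retention of the alkene geometry.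

Further compounds
F1 | step 10 | (1E,4S)-4-(dimethoxymethyl)-2-ethyl-1-iodohex-1-ene | I/C=C(CC)/C[C@H](CC)C(OC)OC
F2 | step 10 | [(3R,4E)-3-ethylhept-4-en-1-yl]zinc iodide | CC/C=C/[C@H](CC)CC[Zn]I
F3 | step 12 | (2S,8R,9E)-2,4,8-triethyl-1,1-dimethoxydodec-9-en-4-yl triethylsilyl peroxide (both C4 epimers) | CC/C=C/[C@H](CC)CCCC(CC)(OO[Si](CC)(CC)CC)C[C@H](CC)C(OC)OC
F4 | step 13 | (4S,6R)-6-[(1S,4R,5E)-1-(acetoxymercurio)-4-ethyloct-5-en-1-yl]-4,6-diethyl-3-methoxy-1,2-dioxane (both C3 epimers) | CC/C=C/[C@H](CC)CC[C@H]([Hg]OC(C)=O)[C@@]1(CC)C[C@H](CC)C(OC)OO1
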